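**Assumption:** (1R,5R)-(+)-verbenone is bought as the single enantiomer; the carbinol carbon that later becomes the C4 ketone is carried as an epimer mixture and written without a descriptor.

## Retrosynthetic overview

1. Target 23 ⇐ oxidation-level adjustment at C4 of hydroquinone 21, whose aromatic ring is made last by thermal 4π ring opening / 6π electrocyclization (Moore rearrangement) of cyclobutenone 17.
2. 17 ⇐ dimethyl squarate 11 + cyclohexenyllithium 12 (Shapiro), then i-PrLi and a 1,3-carbonyl transposition that places i-Pr next to the carbinol carbon.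
3. 12 ⇐ α-silyloxy ketone 9 ⇐ regiodefined enol acetate 5 (α-hydroxylation supplies the future C4 oxygen).
4. 5 ⇐ cyclobutane fragmentation of pinanone 4 ⇐ (1R,5R)-verbenone 1 + propanoate homoenolate; addition anti to the CMe2 bridge sets the quaternary centre, and bridgehead C5 becomes the isopropenyl-bearing carbon.
5. Ring order: cyclohexanone ring (unveiled from the pinane, later the tetralone ring) → cyclobutenone → hydroquinone ring.

## Route

Step 1
Reactants: 1 (1R,5R)-verbenone; 2 (1-ethoxycyclopropoxy)trimethylsilane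
Product: 4 ethyl 3-[(1R,2R,5R)-2,6,6-trimethyl-4-oxobicyclo[3.1.1]heptan-2-yl]propanoate, via silyl enol ether 3 (not isolated)
Conditions: 2 (2 equiv), ZnCl2 (1 equiv), Et2O, rt; then 1, CuBr·SMe2 (10 mol %), HMPA, THF, 0 °C to rt; 1 M HCl work-up
Reagents that add atoms: none
Why: Copper-catalysed conjugate addition of the zinc ester homoenolate (Nakamura–Kuwajima type, driven by the TMSCl formed in the flask) to the enone; the nucleophile enters C4 from the face opposite the gem-dimethyl bridge, so the quaternary centre is set by the two bought bridgehead centres.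

Step 2
Reactants: 4 ethyl 3-[(1R,2R,5R)-2,6,6-trimethyl-4-oxobicyclo[3.1.1]heptan-2-yl]propanoate
Product: 5 ethyl 3-[(1R,6S)-3-acetyloxy-1-methyl-6-(prop-1-en-2-yl)cyclohex-3-en-1-yl]propanoate
Conditions: BF3·OEt2, Zn(OAc)2, Ac2O, 0 °C to rt
Reagents that add atoms: acetic anhydride, CC(=O)OC(C)=O
Why: Lewis-acid-promoted, carbonyl-assisted heterolysis of the strained cyclobutane bond α to the ketone (retro-Prins-type fragmentation) gives an enol trapped as its acetate and a tertiary cation that loses a proton to the isopropenyl group; no stereocentre is touched and the enol acetate points to the carbon that becomes C4.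

Step 3
Reactants: 5 ethyl 3-[(1R,6S)-3-acetyloxy-1-methyl-6-(prop-1-en-2-yl)cyclohex-3-en-1-yl]propanoate
Product: 7 ethyl 3-[(1R,2S)-4-hydroxy-1-methyl-5-oxo-2-(prop-1-en-2-yl)cyclohexyl]propanoate, via potassium enolate 6 (not isolated)
Conditions: KOt-Bu (1.05 equiv), THF, −78 °C; (±)-2-(phenylsulfonyl)-3-phenyloxaziridine, −78 °C; AcOH quench
Reagents that add atoms: 2-(phenylsulfonyl)-3-phenyloxaziridine, O=S(=O)(c1ccccc1)N1OC1c1ccccc1
Why: Alkoxide cleavage of the enol acetate releases the regiodefined enolate, which undergoes Davis α-hydroxylation; the new carbinol centre forms without control and is erased when it is oxidised in step 10.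

Step 4
Reactants: 7 ethyl 3-[(1R,2S)-4-hydroxy-1-methyl-5-oxo-2-(prop-1-en-2-yl)cyclohexyl]propanoate
Product: 8 ethyl 3-[(1R,2S)-4-{[tert-butyl(dimethyl)silyl]oxy}-1-methyl-5-oxo-2-(prop-1-en-2-yl)cyclohexyl]propanoate
Conditions: TBSOTf, 2,6-lutidine, CH2Cl2, −78 to 0 °C; aq. NaHCO3
Reagents that add atoms: tert-butyldimethylsilyl trifluoromethanesulfonate, CC(C)(C)[Si](C)(C)OS(=O)(=O)C(F)(F)F
Why: Standard silylation of the secondary alcohol; the silyl ether survives the organolithium steps and makes this α-carbon a tertiary CH, which steers the later Shapiro deprotonation to the other side.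

Step 5
Reactants: 8 ethyl 3-[(1R,2S)-4-{[tert-butyl(dimethyl)silyl]oxy}-1-methyl-5-oxo-2-(prop-1-en-2-yl)cyclohexyl]propanoate
Product: 9 3-[(1R,2S)-4-{[tert-butyl(dimethyl)silyl]oxy}-1-methyl-5-oxo-2-(prop-1-en-2-yl)cyclohexyl]propanoic acid
Conditions: LiOH, THF–H2O, rt; then 1 M HCl to pH 3
Reagents that add atoms: lithium hydroxide, [Li+].[OH-]
Why: Saponification frees the acid, which as its lithium carboxylate is inert to the alkyllithium steps that an ester would not survive; the only epimerisable centre is the carbinol carbon, which does not matter.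

Step 6
Reactants: 9 3-[(1R,2S)-4-{[tert-butyl(dimethyl)silyl]oxy}-1-methyl-5-oxo-2-(prop-1-en-2-yl)cyclohexyl]propanoic acid
Product: 10 3-[(1R,2S)-4-{[tert-butyl(dimethyl)silyl]oxy}-1-methyl-2-(prop-1-en-2-yl)-5-{2-[2,4,6-tri(propan-2-yl)benzenesulfonyl]hydrazinylidene}cyclohexyl]propanoic acid
Conditions: 2,4,6-triisopropylbenzenesulfonyl hydrazide (1.05 equiv), THF, 4 Å MS, rt
Reagents that add atoms: 2,4,6-tri(propan-2-yl)benzenesulfonohydrazide, CC(C)c1cc(C(C)C)c(S(=O)(=O)NN)c(C(C)C)c1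
Why: Condensation to the trisylhydrazone, catalysed by the substrate's own acid; the N–N bond is expected to sit syn to the ring CH2 and away from the silyloxy-bearing carbon.

Step 7
Reactants: 10 3-[(1R,2S)-4-{[tert-butyl(dimethyl)silyl]oxy}-1-methyl-2-(prop-1-en-2-yl)-5-{2-[2,4,6-tri(propan-2-yl)benzenesulfonyl]hydrazinylidene}cyclohexyl]propanoic acid; 11 dimethyl squarate
Product: 14 3-[(1R,6S)-4-{[tert-butyl(dimethyl)silyl]oxy}-3-[2,3-dimethoxy-4-oxo-1-(trimethylsilyloxy)cyclobut-2-en-1-yl]-1-methyl-6-(prop-1-en-2-yl)cyclohex-2-en-1-yl]propanoic acid, via vinyllithium 12 (not isolated), via bis-silyl adduct 13 (not isolated)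
Conditions: n-BuLi (3.1 equiv), TMEDA, THF, −78 to 0 °C; 11 (1.2 equiv), −78 °C; TMSCl (3.5 equiv); aq. NH4Cl
Reagents that add atoms: chlorotrimethylsilane, C[Si](C)(C)Cl
Why: Shapiro reaction in which syn-directed deprotonation at the CH2 (not the silyloxy CH) and loss of sulfinate and N2 give vinyllithium 12, which adds 1,2 to a squarate carbonyl; silylation caps the tertiary alkoxide, and the new carbinol centre is destroyed in step 9.

Step 8
Reactants: 14 3-[(1R,6S)-4-{[tert-butyl(dimethyl)silyl]oxy}-3-[2,3-dimethoxy-4-oxo-1-(trimethylsilyloxy)cyclobut-2-en-1-yl]-1-methyl-6-(prop-1-en-2-yl)cyclohex-2-en-1-yl]propanoic acid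
Product: 17 3-[(1R,6S)-4-{[tert-butyl(dimethyl)silyl]oxy}-3-[3-methoxy-4-oxo-2-(propan-2-yl)-1-(trimethylsilyloxy)cyclobut-2-en-1-yl]-1-methyl-6-(prop-1-en-2-yl)cyclohex-2-en-1-yl]propanoic acid, via dilithium alkoxide 15 (not isolated), via bis-trifluoroacetate 16 (not isolated)
Conditions: i-PrLi (2.1 equiv), THF, −78 °C; (CF3CO)2O (2.2 equiv), −78 to −20 °C; aq. NaHCO3
Reagents that add atoms: isopropyllithium, [Li]C(C)C; water, O
Why: 1,2-Addition of i-PrLi to the remaining carbonyl, trifluoroacetylation of the new alkoxide, ionisation to the methoxy-stabilised allyl cation and hydrolysis amount to a Stork–Danheiser-type 1,3-carbonyl transposition that puts isopropyl on the carbon next to the silyloxy carbinol; the silyl ether keeps the alkenyl carbinol from ionising instead.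

Step 9
Reactants: 17 3-[(1R,6S)-4-{[tert-butyl(dimethyl)silyl]oxy}-3-[3-methoxy-4-oxo-2-(propan-2-yl)-1-(trimethylsilyloxy)cyclobut-2-en-1-yl]-1-methyl-6-(prop-1-en-2-yl)cyclohex-2-en-1-yl]propanoic acid
Product: 21 3-[(1S,2S)-4,5,8-trihydroxy-7-methoxy-1-methyl-6-(propan-2-yl)-2-(prop-1-en-2-yl)-1,2,3,4-tetrahydronaphthalen-1-yl]propanoic acid, via dienylketene 18 (not isolated), via cyclohexadienone 19 (not isolated), via aryl silyl ether 20 (not isolated)
Conditions: PhMe (0.01 M, degassed), 110 °C, 2 h; then TBAF (3.5 equiv), THF, 0 °C; aq. NH4Cl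
Reagents that add atoms: none
Why: Moore rearrangement, in which thermal 4π-electrocyclic ring opening (silyloxy rotating outward) gives the (Z)-dienylketene and 6π-electrocyclisation onto the cyclohexene CH followed by tautomerisation builds the hexasubstituted hydroquinone with OH, i-Pr, OMe and OH in the required order; fluoride then removes both silyl groups, and the two stereocentres are spectators.

Step 10
Reactants: 21 3-[(1S,2S)-4,5,8-trihydroxy-7-methoxy-1-methyl-6-(propan-2-yl)-2-(prop-1-en-2-yl)-1,2,3,4-tetrahydronaphthalen-1-yl]propanoic acid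
Product: 23 3-[(1S,2S)-5,8-dihydroxy-7-methoxy-1-methyl-4-oxo-6-(propan-2-yl)-2-(prop-1-en-2-yl)-1,2,3,4-tetrahydronaphthalen-1-yl]propanoic acid, via acylquinone 22 (not isolated)
Conditions: Dess–Martin periodinane (2.5 equiv), NaHCO3, CH2Cl2, 0 °C; then aq. Na2S2O4, EtOAc, rt
Reagents that add atoms: none
Why: Dess–Martin oxidation takes the hydroquinone to the quinone and the carbinol to the ketone, and dithionite reduces only the quinone back to give the hydrogen-bonded 5,8-dihydroxy-1-tetralone; C2 is β to the new ketone and C1 is quaternary, so neither can epimerise.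

## Compound list

1 | (1R,5R)-(+)-verbenone, (1R,5R)-4,6,6-trimethylbicyclo[3.1.1]hept-3-en-2-one | CC1=CC(=O)[C@@H]2C[C@H]1C2(C)C | starting material
2 | (1-ethoxycyclopropoxy)trimethylsilane | CCOC1(O[Si](C)(C)C)CC1 | starting material
3 | ethyl 3-[(1S,2S,5R)-2,6,6-trimethyl-4-(trimethylsilyloxy)bicyclo[3.1.1]hept-3-en-2-yl]propanoate (silyl enol ether of 4) | CCOC(=O)CC[C@]1(C)C=C(O[Si](C)(C)C)[C@@H]2C[C@H]1C2(C)C | intermediate (not isolated)
4 | ethyl 3-[(1R,2R,5R)-2,6,6-trimethyl-4-oxobicyclo[3.1.1]heptan-2-yl]propanoate (ester chain anti to the CMe2 bridge) | CCOC(=O)CC[C@]1(C)CC(=O)[C@@H]2C[C@H]1C2(C)C | intermediate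
5 | ethyl 3-[(1R,6S)-3-acetyloxy-1-methyl-6-(prop-1-en-2-yl)cyclohex-3-en-1-yl]propanoate | C=C(C)[C@@H]1CC=C(OC(C)=O)C[C@@]1(C)CCC(=O)OCC | intermediate
6 | potassium (4S,5R)-5-(3-ethoxy-3-oxopropyl)-5-methyl-4-(prop-1-en-2-yl)cyclohex-1-en-1-olate | C=C(C)[C@@H]1CC=C(O[K])C[C@@]1(C)CCC(=O)OCC | intermediate (not isolated)
7 | ethyl 3-[(1R,2S)-4-hydroxy-1-methyl-5-oxo-2-(prop-1-en-2-yl)cyclohexyl]propanoate (C4 epimers) | C=C(C)[C@@H]1CC(O)C(=O)C[C@@]1(C)CCC(=O)OCC | intermediate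
8 | ethyl 3-[(1R,2S)-4-{[tert-butyl(dimethyl)silyl]oxy}-1-methyl-5-oxo-2-(prop-1-en-2-yl)cyclohexyl]propanoate (C4 epimers) | C=C(C)[C@@H]1CC(O[Si](C)(C)C(C)(C)C)C(=O)C[C@@]1(C)CCC(=O)OCC | intermediate
9 | 3-[(1R,2S)-4-{[tert-butyl(dimethyl)silyl]oxy}-1-methyl-5-oxo-2-(prop-1-en-2-yl)cyclohexyl]propanoic acid (C4 epimers) | C=C(C)[C@@H]1CC(O[Si](C)(C)C(C)(C)C)C(=O)C[C@@]1(C)CCC(=O)O | intermediate
10 | 3-[(1R,2S)-4-{[tert-butyl(dimethyl)silyl]oxy}-1-methyl-2-(prop-1-en-2-yl)-5-{2-[2,4,6-tri(propan-2-yl)benzenesulfonyl]hydrazinylidene}cyclohexyl]propanoic acid (C4 epimers) | C=C(C)[C@@H]1CC(O[Si](C)(C)C(C)(C)C)C(=NNS(=O)(=O)c2c(C(C)C)cc(C(C)C)cc2C(C)C)C[C@@]1(C)CCC(=O)O | intermediate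
11 | dimethyl squarate, 3,4-dimethoxycyclobut-3-ene-1,2-dione | COC1=C(OC)C(=O)C1=O | starting material
12 | lithium 3-[(1R,6S)-4-{[tert-butyl(dimethyl)silyl]oxy}-3-lithio-1-methyl-6-(prop-1-en-2-yl)cyclohex-2-en-1-yl]propanoate (vinyllithium) | C=C(C)[C@@H]1CC(O[Si](C)(C)C(C)(C)C)C([Li])=C[C@@]1(C)CCC(=O)O[Li] | intermediate (not isolated)
13 | trimethylsilyl ester of 14 (bis-silyl adduct; carbinol carbon unassigned) | C=C(C)[C@@H]1CC(O[Si](C)(C)C(C)(C)C)C(=C[C@@]1(C)CCC(=O)O[Si](C)(C)C)C2(O[Si](C)(C)C)C(OC)=C(OC)C2=O | intermediate (not isolated)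
14 | 3-[(1R,6S)-4-{[tert-butyl(dimethyl)silyl]oxy}-3-[2,3-dimethoxy-4-oxo-1-(trimethylsilyloxy)cyclobut-2-en-1-yl]-1-methyl-6-(prop-1-en-2-yl)cyclohex-2-en-1-yl]propanoic acid (diastereomer mixture at the two carbinol carbons) | C=C(C)[C@@H]1CC(O[Si](C)(C)C(C)(C)C)C(=C[C@@]1(C)CCC(=O)O)C2(O[Si](C)(C)C)C(OC)=C(OC)C2=O | intermediate
15 | dilithium salt of the isopropyl adduct of 14 (tertiary alkoxide and carboxylate) | C=C(C)[C@@H]1CC(O[Si](C)(C)C(C)(C)C)C(=C[C@@]1(C)CCC(=O)O[Li])C2(O[Si](C)(C)C)C(OC)=C(OC)C2(O[Li])C(C)C | intermediate (not isolated)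
16 | tertiary trifluoroacetate and mixed trifluoroacetic anhydride of the isopropyl adduct | C=C(C)[C@@H]1CC(O[Si](C)(C)C(C)(C)C)C(=C[C@@]1(C)CCC(=O)OC(=O)C(F)(F)F)C2(O[Si](C)(C)C)C(OC)=C(OC)C2(OC(=O)C(F)(F)F)C(C)C | intermediate (not isolated)
17 | 3-[(1R,6S)-4-{[tert-butyl(dimethyl)silyl]oxy}-3-[3-methoxy-4-oxo-2-(propan-2-yl)-1-(trimethylsilyloxy)cyclobut-2-en-1-yl]-1-methyl-6-(prop-1-en-2-yl)cyclohex-2-en-1-yl]propanoic acid (diastereomer mixture at the two carbinol carbons) | C=C(C)[C@@H]1CC(O[Si](C)(C)C(C)(C)C)C(=C[C@@]1(C)CCC(=O)O)C2(O[Si](C)(C)C)C(C(C)C)=C(OC)C2=O | intermediate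
18 | (Z)-dienylketene from ring opening of 17 | C=C(C)[C@@H]1CC(O[Si](C)(C)C(C)(C)C)C(=C[C@@]1(C)CCC(=O)O)C(O[Si](C)(C)C)=C(C(C)C)C(OC)=C=O | intermediate (not isolated)
19 | cyclohexa-2,4-dienone from 6π closure (8a-H tautomer of 20) | C=C(C)[C@@H]1CC(O[Si](C)(C)C(C)(C)C)C2=C(O[Si](C)(C)C)C(C(C)C)=C(OC)C(=O)C2[C@@]1(C)CCC(=O)O | intermediate (not isolated)
20 | 3-[(1S,2S)-4-{[tert-butyl(dimethyl)silyl]oxy}-8-hydroxy-7-methoxy-1-methyl-6-(propan-2-yl)-2-(prop-1-en-2-yl)-5-(trimethylsilyloxy)-1,2,3,4-tetrahydronaphthalen-1-yl]propanoic acid | C=C(C)[C@@H]1CC(O[Si](C)(C)C(C)(C)C)c2c(O[Si](C)(C)C)c(C(C)C)c(OC)c(O)c2[C@@]1(C)CCC(=O)O | intermediate (not isolated)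
21 | 3-[(1S,2S)-4,5,8-trihydroxy-7-methoxy-1-methyl-6-(propan-2-yl)-2-(prop-1-en-2-yl)-1,2,3,4-tetrahydronaphthalen-1-yl]propanoic acid (C4 epimers) | C=C(C)[C@@H]1CC(O)c2c(O)c(C(C)C)c(OC)c(O)c2[C@@]1(C)CCC(=O)O | intermediate
22 | 3-[(1S,2S)-7-methoxy-1-methyl-4,5,8-trioxo-6-(propan-2-yl)-2-(prop-1-en-2-yl)-1,2,3,4,5,8-hexahydronaphthalen-1-yl]propanoic acid (acylquinone) | C=C(C)[C@@H]1CC(=O)C2=C([C@@]1(C)CCC(=O)O)C(=O)C(OC)=C(C(C)C)C2=O | intermediate (not isolated)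
23 | 3-[(1S,2S)-5,8-dihydroxy-7-methoxy-1-methyl-4-oxo-6-(propan-2-yl)-2-(prop-1-en-2-yl)-1,2,3,4-tetrahydronaphthalen-1-yl]propanoic acid | C=C(C)[C@@H]1CC(=O)c2c(O)c(C(C)C)c(OC)c(O)c2[C@@]1(C)CCC(=O)O | target

## Step count and risk

Total step count: 10. Longest linear sequence: 10 (1 → 23); 2 and 11 are bought.

The three steps most likely to fail:

**Step 1.** The functionalised zinc–copper reagent may be too sluggish toward the hindered β,β-disubstituted enone. The fallback sets out from 1 and comes back at 4. Addition of the Grignard reagent from 2-(2-bromoethyl)-1,3-dioxolane to 1 with CuBr·SMe2 (THF, −40 °C, NH4Cl work-up) gives (1R,4R,5R)-4-[2-(1,3-dioxolan-2-yl)ethyl]-4,6,6-trimethylbicyclo[3.1.1]heptan-2-one F1, with the same facial selectivity. Jones oxidation (CrO3, H2SO4, aqueous acetone, 0 °C) unmasks and oxidises the aldehyde to 3-[(1R,2R,5R)-2,6,6-trimethyl-4-oxobicyclo[3.1.1]heptan-2-yl]propanoic acid F2, and EtI/K2CO3 in DMF gives 4.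

**Step 7.** The Shapiro reaction runs on a trianion next to a silyloxy group, and the vinyllithium must form on the hindered side. The fallback sets out from 9 and comes back at 12, replacing the syn-directed hydrazone deprotonation by kinetic enolisation away from the silyloxy carbon. LiHMDS (2.2 equiv, THF, −78 °C) then PhNTf2 gives 3-[(1S,6S)-4-{[tert-butyl(dimethyl)silyl]oxy}-1-methyl-6-(prop-1-en-2-yl)-3-(trifluoromethanesulfonyloxy)cyclohex-2-en-1-yl]propanoic acid F3. Coupling with Me3SnSnMe3 (Pd(PPh3)4, LiCl, THF, 60 °C) gives 3-[(1S,6S)-4-{[tert-butyl(dimethyl)silyl]oxy}-1-methyl-6-(prop-1-en-2-yl)-3-(trimethylstannyl)cyclohex-2-en-1-yl]propanoic acid F4. Tin–lithium exchange with MeLi (2.1 equiv, THF, −78 °C) gives 12, which is carried on with 11 and TMSCl as in step 7.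

**Step 8.** i-PrLi may reduce or fail to add to the hindered carbonyl, or the wrong carbinol may ionise. The fallback sets out from 11 (using 12 made as in step 7) and comes back at 21; here the isopropyl group is installed first and a ketal enforces the regiochemistry.
- i-PrMgCl (THF, −78 °C) adds to 11 to give 4-hydroxy-2,3-dimethoxy-4-(propan-2-yl)cyclobut-2-en-1-one F5.
- Ethylene glycol with BF3·OEt2 (CH2Cl2, 0 °C) converts it through the allyl cation into 8-methoxy-7-(propan-2-yl)-1,4-dioxaspiro[4.3]oct-7-en-6-one F6, whose only carbonyl lies next to the isopropyl-bearing carbon.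
- 12 adds to F6 (THF, −78 °C, NH4Cl work-up) to give 3-[(1R,6S)-4-{[tert-butyl(dimethyl)silyl]oxy}-3-[6-hydroxy-8-methoxy-7-(propan-2-yl)-1,4-dioxaspiro[4.3]oct-7-en-6-yl]-1-methyl-6-(prop-1-en-2-yl)cyclohex-2-en-1-yl]propanoic acid F7.
- Oxalic acid on wet silica (CH2Cl2, rt) removes the ketal to give 3-[(1R,6S)-4-{[tert-butyl(dimethyl)silyl]oxy}-3-[1-hydroxy-3-methoxy-4-oxo-2-(propan-2-yl)cyclobut-2-en-1-yl]-1-methyl-6-(prop-1-en-2-yl)cyclohex-2-en-1-yl]propanoic acid F8.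
- Thermolysis (PhMe, 110 °C) gives 3-[(1S,2S)-4-{[tert-butyl(dimethyl)silyl]oxy}-5,8-dihydroxy-7-methoxy-1-methyl-6-(propan-2-yl)-2-(prop-1-en-2-yl)-1,2,3,4-tetrahydronaphthalen-1-yl]propanoic acid F9, and TBAF gives 21.

## Further compounds

F1 | step 1 | (1R,4R,5R)-4-[2-(1,3-dioxolan-2-yl)ethyl]-4,6,6-trimethylbicyclo[3.1.1]heptan-2-one | C1COC(O1)CC[C@]2(C)CC(=O)[C@@H]3C[C@H]2C3(C)C
F2 | step 1 | 3-[(1R,2R,5R)-2,6,6-trimethyl-4-oxobicyclo[3.1.1]heptan-2-yl]propanoic acid | OC(=O)CC[C@]1(C)CC(=O)[C@@H]2C[C@H]1C2(C)C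
F3 | step 7 | 3-[(1S,6S)-4-{[tert-butyl(dimethyl)silyl]oxy}-1-methyl-6-(prop-1-en-2-yl)-3-(trifluoromethanesulfonyloxy)cyclohex-2-en-1-yl]propanoic acid | C=C(C)[C@@H]1CC(O[Si](C)(C)C(C)(C)C)C(OS(=O)(=O)C(F)(F)F)=C[C@@]1(C)CCC(=O)O
F4 | step 7 | 3-[(1S,6S)-4-{[tert-butyl(dimethyl)silyl]oxy}-1-methyl-6-(prop-1-en-2-yl)-3-(trimethylstannyl)cyclohex-2-en-1-yl]propanoic acid | C=C(C)[C@@H]1CC(O[Si](C)(C)C(C)(C)C)C([Sn](C)(C)C)=C[C@@]1(C)CCC(=O)O
F5 | step 8 | 4-hydroxy-2,3-dimethoxy-4-(propan-2-yl)cyclobut-2-en-1-one | COC1=C(OC)C(O)(C(C)C)C1=O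
F6 | step 8 | 8-methoxy-7-(propan-2-yl)-1,4-dioxaspiro[4.3]oct-7-en-6-one | COC1=C(C(C)C)C(=O)C12OCCO2
F7 | step 8 | 3-[(1R,6S)-4-{[tert-butyl(dimethyl)silyl]oxy}-3-[6-hydroxy-8-methoxy-7-(propan-2-yl)-1,4-dioxaspiro[4.3]oct-7-en-6-yl]-1-methyl-6-(prop-1-en-2-yl)cyclohex-2-en-1-yl]propanoic acid | C=C(C)[C@@H]1CC(O[Si](C)(C)C(C)(C)C)C(=C[C@@]1(C)CCC(=O)O)C2(O)C(C(C)C)=C(OC)C23OCCO3
F8 | step 8 | 3-[(1R,6S)-4-{[tert-butyl(dimethyl)silyl]oxy}-3-[1-hydroxy-3-methoxy-4-oxo-2-(propan-2-yl)cyclobut-2-en-1-yl]-1-methyl-6-(prop-1-en-2-yl)cyclohex-2-en-1-yl]propanoic acid | C=C(C)[C@@H]1CC(O[Si](C)(C)C(C)(C)C)C(=C[C@@]1(C)CCC(=O)O)C2(O)C(C(C)C)=C(OC)C2=O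
F9 | step 8 | 3-[(1S,2S)-4-{[tert-butyl(dimethyl)silyl]oxy}-5,8-dihydroxy-7-methoxy-1-methyl-6-(propan-2-yl)-2-(prop-1-en-2-yl)-1,2,3,4-tetrahydronaphthalen-1-yl]propanoic acid | C=C(C)[C@@H]1CC(O[Si](C)(C)C(C)(C)C)c2c(O)c(C(C)C)c(OC)c(O)c2[C@@]1(C)CCC(=O)O
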